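**Retrosynthetic overview**

1. Menaquinone-8 is traced back to its hydroquinone dimethyl ether. No ring is formed in the route: both rings of the naphthoquinone come from menadione, and the quinone is unmasked last.
2. Key disconnection: the C7′–C8′ bond (side chain numbered C1′ to C32′ from the ring). It is made in a one-flask, three-component double Negishi coupling in which a gem-dichloroalkene (C7′ as CCl2), a C31 homoallylzinc reagent (C8′) and Me2Zn (the C7′ methyl) converge on C7′.
3. Enabling feature: C7′ is the doubly carbon-substituted end of the C6′=C7′ trisubstituted alkene, and C8′ is homoallylic to C10′=C11′. In a C6′H=C7′Cl2 precursor the two C–Cl bonds differ only in lying trans or cis to the C5′ chain, so the chain can be placed trans and the methyl cis, which creates the E alkene while the fragments are joined.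
4. C31 iodide: two farnesyl units joined by allylic sulfone alkylation and desulfonylation, then extended by one carbon (oxidation, methylenation, hydroboration, iodination).
5. Dichloroalkene: menadione, then dimethyl ether, aryl bromide, Grignard geranylation, cleavage of the terminal alkene, and dichloromethylenation.

Key step: step 16

Assumption: (2E,6E)-farnesyl bromide, (2E,6E)-farnesyl acetate and geranyl bromide are used as purchased single E isomers, so six of the seven E alkenes of the target are carried in from these terpenes and only C6′=C7′ has to be created.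

**Route**

Step 1
Reactants: 1 (2E,6E)-farnesyl bromide
Product: 2 (2E,6E)-farnesyl phenyl sulfone
Conditions: PhSO2Na, DMF, rt
Reagents that add atoms: sodium benzenesulfinate, [Na+].[O-]S(=O)c1ccccc1
Why: SN2 S-alkylation of the sulfinate by the primary allylic bromide should give the allylic sulfone without touching either E alkene.

Step 2
Reactants: 3 (2E,6E)-farnesyl acetate
Product: 4 (2E,6E,10E)-12-hydroxy-3,7,11-trimethyldodeca-2,6,10-trien-1-yl acetate
Conditions: SeO2 (cat.), tBuOOH, salicylic acid (cat.), CH2Cl2, 0 °C to rt, stopped at partial conversion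
Reagents that add atoms: tert-butyl hydroperoxide, CC(C)(C)OO; selenium dioxide (catalytic oxygen carrier), O=[Se]=O
Why: The SeO2-catalysed allylic oxidation (Riley-type ene reaction followed by a [2,3]-sigmatropic shift) should hydroxylate the E-methyl group of the terminal, most electron-rich alkene and leave an E allylic alcohol, the C2=C3 alkene being deactivated by the allylic acetate.

Step 3
Reactants: 4 (2E,6E,10E)-12-hydroxy-3,7,11-trimethyldodeca-2,6,10-trien-1-yl acetate
Product: 5 (2E,6E,10E)-12-bromo-3,7,11-trimethyldodeca-2,6,10-trien-1-yl acetate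
Conditions: CBr4, PPh3, CH2Cl2, 0 °C
Reagents that add atoms: carbon tetrabromide, BrC(Br)(Br)Br
Why: The Appel reaction should convert the primary allylic alcohol into the primary bromide by SN2 displacement of the oxyphosphonium group, without allylic transposition and without affecting the acetate.

Step 4
Reactants: 2 (2E,6E)-farnesyl phenyl sulfone; 5 (2E,6E,10E)-12-bromo-3,7,11-trimethyldodeca-2,6,10-trien-1-yl acetate
Product: 7 (2E,6E,10E,14E,18E)-3,7,11,15,19,23-hexamethyl-13-(phenylsulfonyl)tetracosa-2,6,10,14,18,22-hexaen-1-yl acetate (racemic at C13), via lithiated sulfone 6 (not isolated)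
Conditions: nBuLi, THF, −78 °C; then 5, −78 to −30 °C
Reagents that add atoms: none
Why: α-Alkylation of the allylic sulfonyl carbanion by the primary allylic bromide (Julia-type sulfone coupling) should be faster at low temperature than acyl transfer from the acetate; the new C13 stereocentre forms as a racemate and is erased in step 5.

Step 5
Reactants: 7 the C30 sulfone acetate
Product: 9 all-E-hexaprenol, (2E,6E,10E,14E,18E)-3,7,11,15,19,23-hexamethyltetracosa-2,6,10,14,18,22-hexaen-1-ol, via lithium alkoxide 8 (not isolated)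
Conditions: LiEt3BH (5 equiv), THF, 0 °C; then PdCl2(dppp) (5 mol%), 0 °C to rt
Reagents that add atoms: none
Why: The hydride should first cleave the acetate (so that no allylic ester remains when palladium is added), and palladium-catalysed hydride desulfonylation through a π-allylpalladium intermediate should then deliver hydride to the less substituted terminus C13, keeping the C14=C15 alkene in place and E.

Step 6
Reactants: 9 all-E-hexaprenol
Product: 10 all-E-hexaprenal, (2E,6E,10E,14E,18E)-3,7,11,15,19,23-hexamethyltetracosa-2,6,10,14,18,22-hexaenal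
Conditions: MnO2 (activated, excess), hexane/CH2Cl2, rt
Reagents that add atoms: none
Why: MnO2 oxidation is selective for the allylic alcohol and should give the enal without E/Z isomerisation or over-oxidation.

Step 7
Reactants: 10 all-E-hexaprenal
Product: 11 (3E,7E,11E,15E,19E)-4,8,12,16,20,24-hexamethylpentacosa-1,3,7,11,15,19,23-heptaene
Conditions: Ph3PCH3Br, KOtBu, THF, 0 °C; then 10, 0 °C to rt
Reagents that add atoms: methyltriphenylphosphonium bromide, C[P+](c1ccccc1)(c1ccccc1)c1ccccc1.[Br-]
Why: Wittig methylenation of the enal proceeds by 1,2-addition and should give the terminal 1,3-diene with the C3=C4 geometry unchanged.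

Step 8
Reactants: 11 the C31 heptaene
Product: 13 homohexaprenol, (3E,7E,11E,15E,19E)-4,8,12,16,20,24-hexamethylpentacosa-3,7,11,15,19,23-hexaen-1-ol, via B-alkyl-9-BBN 12 (not isolated)
Conditions: 9-BBN (1.1 equiv), THF, 0 °C to rt; then NaOH aq., 30% H2O2, 0 °C to rt
Reagents that add atoms: hydrogen peroxide, OO
Why: Anti-Markovnikov hydroboration with the bulky 9-BBN should occur only at the single monosubstituted alkene, since the six trisubstituted alkenes react far more slowly, and oxidation then gives the primary homoallylic alcohol.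

Step 9
Reactants: 13 homohexaprenol
Product: 14 homohexaprenyl iodide, (6E,10E,14E,18E,22E)-25-iodo-2,6,10,14,18,22-hexamethylpentacosa-2,6,10,14,18,22-hexaene
Conditions: I2, PPh3, imidazole, CH2Cl2, 0 °C to rt, dark
Reagents that add atoms: iodine, II
Why: Appel-type iodination should displace the activated primary hydroxyl by iodide in an SN2 reaction under conditions that leave the polyene untouched.

Step 10
Reactants: 15 menadione (2-methylnaphthalene-1,4-dione)
Product: 17 1,4-dimethoxy-2-methylnaphthalene, via menadiol 16 (not isolated)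
Conditions: Na2S2O4, H2O/THF, rt; then NaOH aq., Me2SO4, Bu4NBr (cat.), rt
Reagents that add atoms: dimethyl sulfate, COS(=O)(=O)OC
Why: Dithionite reduction to the hydroquinone followed directly by Williamson O-methylation (a reductive methylation) should protect the quinone as a base- and organometal-stable dimethyl ether.

Step 11
Reactants: 17 1,4-dimethoxy-2-methylnaphthalene
Product: 18 2-bromo-1,4-dimethoxy-3-methylnaphthalene
Conditions: Br2, CH2Cl2, 0 °C
Reagents that add atoms: bromine, BrBr
Why: Electrophilic aromatic bromination should go to the only free position of the electron-rich, oxygen-substituted ring.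

Step 12
Reactants: 18 2-bromo-1,4-dimethoxy-3-methylnaphthalene; 19 geranyl bromide, (2E)-1-bromo-3,7-dimethylocta-2,6-diene
Product: 21 2-[(2E)-3,7-dimethylocta-2,6-dien-1-yl]-1,4-dimethoxy-3-methylnaphthalene, via aryl Grignard reagent 20 (not isolated)
Conditions: Mg turnings, THF, 50 °C; then Li2CuCl4 (3 mol%), 19, THF, −10 °C to rt
Reagents that add atoms: none
Why: Copper-catalysed coupling of the aryl Grignard reagent with the primary allylic bromide (Kochi-type, α-selective SN2) should attach the geranyl group at C1′ with the C2′=C3′ E geometry retained.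

Step 13
Reactants: 21 the geranyl arene
Product: 23 2-[(2E)-5-(3,3-dimethyloxiran-2-yl)-3-methylpent-2-en-1-yl]-1,4-dimethoxy-3-methylnaphthalene (racemic), via bromohydrin 22 (not isolated)
Conditions: NBS, THF/H2O (3:1), 0 °C; then K2CO3, MeOH, rt
Reagents that add atoms: water, O
Why: Bromohydrin formation in aqueous THF should favour the terminal, sterically most accessible trisubstituted alkene, and intramolecular Williamson closure then gives the terminal epoxide, whose racemic stereocentre is removed in step 14.

Step 14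
Reactants: 23 the terminal epoxide
Product: 24 (4E)-6-(1,4-dimethoxy-3-methylnaphthalen-2-yl)-4-methylhex-4-enal
Conditions: H5IO6, THF/Et2O, 0 °C
Reagents that add atoms: none
Why: Periodic acid should open the epoxide at its tertiary carbon, so that the epoxide oxygen stays on the CH carbon and becomes the aldehyde oxygen, and should cleave the resulting glycol (Malaprade-type cleavage) to the aldehyde and acetone, leaving the C2′=C3′ alkene and the aryl ethers intact.

Step 15
Reactants: 24 the aldehyde
Product: 25 2-[(2E)-7,7-dichloro-3-methylhepta-2,6-dien-1-yl]-1,4-dimethoxy-3-methylnaphthalene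
Conditions: PPh3, BrCCl3, MeCN, 0 °C to rt
Reagents that add atoms: bromotrichloromethane, ClC(Cl)(Cl)Br
Why: Wittig-type dichloromethylenation by Ph3P=CCl2 generated in the flask should convert the aldehyde carbon C6′ into the C6′H=C7′Cl2 unit under nearly neutral conditions.

Step 16
Reactants: 14 homohexaprenyl iodide; 25 the gem-dichloroalkene
Product: 28 menaquinone-8 hydroquinone dimethyl ether, 2-[(2E,6E,10E,14E,18E,22E,26E)-3,7,11,15,19,23,27,31-octamethyldotriaconta-2,6,10,14,18,22,26,30-octaen-1-yl]-1,4-dimethoxy-3-methylnaphthalene, via homohexaprenylzinc iodide 26 (not isolated), via (Z)-chloroalkene 27 (not isolated)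
Conditions: 14, Zn dust (activated with BrCH2CH2Br and Me3SiCl), LiCl, THF, 40 °C; then 25, PdCl2(DPEphos) (3 mol%), THF/DMF, 23 to 50 °C; then Pd(PtBu3)2 (5 mol%), Me2Zn (2.5 equiv), 50 °C
Reagents that add atoms: dimethylzinc, C[Zn]C
Why: Zinc inserts into the primary C–I bond of 14 to give homoallylzinc 26; zerovalent palladium carrying the wide-bite-angle DPEphos ligand then adds to the C7′–Cl bond of 25 that lies trans to the C5′ chain (cis to the small C6′–H), and transmetalation with 26 followed by reductive elimination forms the C7′–C8′ bond and gives (Z)-chloroalkene 27, whose remaining, now unactivated C–Cl bond is opened only by the electron-rich Pd(PtBu3)2 and is methylated by Me2Zn with retention. The closest known reaction type is the palladium-catalysed trans-selective monoalkylation of 1,1-dichloro-1-alkenes with alkylzinc reagents followed by stereoretentive Negishi methylation of the 2-chloro-2-alkene, itself an extension of the homoallylzinc–alkenyl halide coupling used for 1,5-dienes. No ring is closed and no stereocentre is formed; the one stereochemical element created, the E geometry of C6′=C7′, is controlled by the order of the two substitutions (C31 chain first at the less hindered trans C–Cl, methyl second with retention). The step needs mono- rather than double alkylation by 26, which the substrate secures because the monochloride 27 is inert to the DPEphos catalyst and 26 is used in slight excess only, and it needs retention in the methylation, for which Pd(PtBu3)2 is chosen. β-Hydride elimination from the homoallylpalladium intermediate should be outrun by reductive elimination, and the aryl methyl ethers and the seven other alkenes are inert to organozinc reagents. In this single operation three components converge on C7′, the full C51 skeleton is completed and the last E-trisubstituted alkene is made instead of carried.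

Step 17
Reactants: 28 menaquinone-8 hydroquinone dimethyl ether
Product: 29 menaquinone-8
Conditions: (NH4)2Ce(NO3)6 (2.5 equiv), MeCN/H2O/CH2Cl2, 0 °C
Reagents that add atoms: water, O
Why: Oxidative demethylation by tetravalent cerium proceeds by single-electron oxidation of the electron-rich 1,4-dimethoxynaphthalene, which should be much faster than any attack on the isolated trisubstituted alkenes, and gives the 1,4-naphthoquinone directly.

**Compound list**

1 | (2E,6E)-farnesyl bromide, (2E,6E)-1-bromo-3,7,11-trimethyldodeca-2,6,10-triene | CC(C)=CCC/C(C)=C/CC/C(C)=C/CBr | starting material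
2 | (2E,6E)-farnesyl phenyl sulfone | CC(C)=CCC/C(C)=C/CC/C(C)=C/CS(=O)(=O)c1ccccc1 | intermediate
3 | (2E,6E)-farnesyl acetate | CC(C)=CCC/C(C)=C/CC/C(C)=C/COC(C)=O | starting material
4 | (2E,6E,10E)-12-hydroxy-3,7,11-trimethyldodeca-2,6,10-trien-1-yl acetate | OC/C(C)=C/CC/C(C)=C/CC/C(C)=C/COC(C)=O | intermediate
5 | (2E,6E,10E)-12-bromo-3,7,11-trimethyldodeca-2,6,10-trien-1-yl acetate | BrC/C(C)=C/CC/C(C)=C/CC/C(C)=C/COC(C)=O | intermediate
6 | 1-lithio-(2E,6E)-farnesyl phenyl sulfone (lithiated sulfone) | CC(C)=CCC/C(C)=C/CC/C(C)=C/C([Li])S(=O)(=O)c1ccccc1 | intermediate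
7 | (2E,6E,10E,14E,18E)-3,7,11,15,19,23-hexamethyl-13-(phenylsulfonyl)tetracosa-2,6,10,14,18,22-hexaen-1-yl acetate, racemic at C13 | CC(C)=CCC/C(C)=C/CC/C(C)=C/C(S(=O)(=O)c1ccccc1)C/C(C)=C/CC/C(C)=C/CC/C(C)=C/COC(C)=O | intermediate
8 | lithium (2E,6E,10E,14E,18E)-3,7,11,15,19,23-hexamethyl-13-(phenylsulfonyl)tetracosa-2,6,10,14,18,22-hexaen-1-olate, racemic | CC(C)=CCC/C(C)=C/CC/C(C)=C/C(S(=O)(=O)c1ccccc1)C/C(C)=C/CC/C(C)=C/CC/C(C)=C/C[O-].[Li+] | intermediate
9 | all-E-hexaprenol, (2E,6E,10E,14E,18E)-3,7,11,15,19,23-hexamethyltetracosa-2,6,10,14,18,22-hexaen-1-ol | CC(C)=CCC/C(C)=C/CC/C(C)=C/CC/C(C)=C/CC/C(C)=C/CC/C(C)=C/CO | intermediate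
10 | all-E-hexaprenal, (2E,6E,10E,14E,18E)-3,7,11,15,19,23-hexamethyltetracosa-2,6,10,14,18,22-hexaenal | CC(C)=CCC/C(C)=C/CC/C(C)=C/CC/C(C)=C/CC/C(C)=C/CC/C(C)=C/C=O | intermediate
11 | (3E,7E,11E,15E,19E)-4,8,12,16,20,24-hexamethylpentacosa-1,3,7,11,15,19,23-heptaene | CC(C)=CCC/C(C)=C/CC/C(C)=C/CC/C(C)=C/CC/C(C)=C/CC/C(C)=C/C=C | intermediate
12 | 9-[(3E,7E,11E,15E,19E)-4,8,12,16,20,24-hexamethylpentacosa-3,7,11,15,19,23-hexaen-1-yl]-9-borabicyclo[3.3.1]nonane | CC(C)=CCC/C(C)=C/CC/C(C)=C/CC/C(C)=C/CC/C(C)=C/CC/C(C)=C/CCB1C2CCCC1CCC2 | intermediate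
13 | homohexaprenol, (3E,7E,11E,15E,19E)-4,8,12,16,20,24-hexamethylpentacosa-3,7,11,15,19,23-hexaen-1-ol | CC(C)=CCC/C(C)=C/CC/C(C)=C/CC/C(C)=C/CC/C(C)=C/CC/C(C)=C/CCO | intermediate
14 | homohexaprenyl iodide, (6E,10E,14E,18E,22E)-25-iodo-2,6,10,14,18,22-hexamethylpentacosa-2,6,10,14,18,22-hexaene | CC(C)=CCC/C(C)=C/CC/C(C)=C/CC/C(C)=C/CC/C(C)=C/CC/C(C)=C/CCI | intermediate
15 | menadione, 2-methylnaphthalene-1,4-dione | CC1=CC(=O)c2ccccc2C1=O | starting material
16 | menadiol, 2-methylnaphthalene-1,4-diol | Cc1cc(O)c2ccccc2c1O | intermediate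
17 | 1,4-dimethoxy-2-methylnaphthalene | Cc1cc(OC)c2ccccc2c1OC | intermediate
18 | 2-bromo-1,4-dimethoxy-3-methylnaphthalene | Cc1c(Br)c(OC)c2ccccc2c1OC | intermediate
19 | geranyl bromide, (2E)-1-bromo-3,7-dimethylocta-2,6-diene | CC(C)=CCC/C(C)=C/CBr | starting material
20 | (1,4-dimethoxy-3-methylnaphthalen-2-yl)magnesium bromide | Cc1c([Mg]Br)c(OC)c2ccccc2c1OC | intermediate
21 | 2-[(2E)-3,7-dimethylocta-2,6-dien-1-yl]-1,4-dimethoxy-3-methylnaphthalene | CC(C)=CCC/C(C)=C/Cc1c(C)c(OC)c2ccccc2c1OC | intermediate
22 | 2-[(2E)-6-bromo-7-hydroxy-3,7-dimethyloct-2-en-1-yl]-1,4-dimethoxy-3-methylnaphthalene, racemic | CC(C)(O)C(Br)CC/C(C)=C/Cc1c(C)c(OC)c2ccccc2c1OC | intermediate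
23 | 2-[(2E)-5-(3,3-dimethyloxiran-2-yl)-3-methylpent-2-en-1-yl]-1,4-dimethoxy-3-methylnaphthalene, racemic | CC1(C)OC1CC/C(C)=C/Cc1c(C)c(OC)c2ccccc2c1OC | intermediate
24 | (4E)-6-(1,4-dimethoxy-3-methylnaphthalen-2-yl)-4-methylhex-4-enal | O=CCC/C(C)=C/Cc1c(C)c(OC)c2ccccc2c1OC | intermediate
25 | 2-[(2E)-7,7-dichloro-3-methylhepta-2,6-dien-1-yl]-1,4-dimethoxy-3-methylnaphthalene | ClC(Cl)=CCC/C(C)=C/Cc1c(C)c(OC)c2ccccc2c1OC | intermediate
26 | [(3E,7E,11E,15E,19E)-4,8,12,16,20,24-hexamethylpentacosa-3,7,11,15,19,23-hexaen-1-yl]zinc iodide (homohexaprenylzinc iodide, LiCl adduct) | CC(C)=CCC/C(C)=C/CC/C(C)=C/CC/C(C)=C/CC/C(C)=C/CC/C(C)=C/CC[Zn]I | intermediate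
27 | 2-[(2E,6Z,10E,14E,18E,22E,26E)-7-chloro-3,11,15,19,23,27,31-heptamethyldotriaconta-2,6,10,14,18,22,26,30-octaen-1-yl]-1,4-dimethoxy-3-methylnaphthalene | CC(C)=CCC/C(C)=C/CC/C(C)=C/CC/C(C)=C/CC/C(C)=C/CC/C(C)=C/CC/C(Cl)=C/CC/C(C)=C/Cc1c(C)c(OC)c2ccccc2c1OC | intermediate
28 | menaquinone-8 hydroquinone dimethyl ether, 2-[(2E,6E,10E,14E,18E,22E,26E)-3,7,11,15,19,23,27,31-octamethyldotriaconta-2,6,10,14,18,22,26,30-octaen-1-yl]-1,4-dimethoxy-3-methylnaphthalene | CC(C)=CCC/C(C)=C/CC/C(C)=C/CC/C(C)=C/CC/C(C)=C/CC/C(C)=C/CC/C(C)=C/CC/C(C)=C/Cc1c(C)c(OC)c2ccccc2c1OC | intermediate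
29 | menaquinone-8, 2-methyl-3-[(2E,6E,10E,14E,18E,22E,26E)-3,7,11,15,19,23,27,31-octamethyldotriaconta-2,6,10,14,18,22,26,30-octaen-1-yl]naphthalene-1,4-dione | CC(C)=CCC/C(C)=C/CC/C(C)=C/CC/C(C)=C/CC/C(C)=C/CC/C(C)=C/CC/C(C)=C/CC/C(C)=C/CC1=C(C)C(=O)c2ccccc2C1=O | target

**Step count and risks**

Total step count: 17.
Longest linear sequence: 10 steps (steps 2, 3, 4, 5, 6, 7, 8, 9, 16, 17, from 3 to 29).

Steps most likely to fail:

1. Step 16. The first oxidative addition may not discriminate fully between the two C–Cl bonds, the zinc reagent may substitute both chlorides, or the alkene geometry may be partly lost during the methylation. The fallback separates the two bond formations and puts the methyl group in before the fragments are joined; it sets out from 25 (with 26 made from 14 as in step 16) and comes back at 28. Treatment of 25 with nBuLi (2.2 equiv, THF, −78 to 0 °C; Corey–Fuchs-type elimination to the chloroalkyne and lithium–chlorine exchange to the lithium acetylide) and then MeI should give the methyl alkyne 2-[(2E)-3-methyloct-2-en-6-yn-1-yl]-1,4-dimethoxy-3-methylnaphthalene F1. Hydrozirconation with Cp2Zr(H)Cl under equilibrating conditions (slight excess, THF, 50 °C) places zirconium on the methyl-bearing alkyne carbon by syn addition, and iodinolysis (I2, 0 °C) should give the alkenyl iodide 2-[(2E,6E)-7-iodo-3-methylocta-2,6-dien-1-yl]-1,4-dimethoxy-3-methylnaphthalene F2. Negishi coupling of F2 with 26 (Pd(PPh3)4, THF, rt), the classical homoallylzinc–alkenyl iodide coupling, should then form the same C7′–C8′ bond with retention and give 28.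

2. Step 13. Bromonium formation may not discriminate between the C6′=C7′ and C2′=C3′ alkenes, and the electron-rich arene may be brominated. The fallback moves the differentiation of the two alkenes to a stage where the substrate itself biases it; it sets out from 19 and 18 and comes back at 23. Epoxidation of 19 with mCPBA (NaHCO3, CH2Cl2, −10 °C) should occur at the remote alkene, because the allylic C–Br bond deactivates C2=C3, and give 6,7-epoxygeranyl bromide F3. Coupling of F3 with the Grignard reagent 20 made from 18 (Li2CuCl4 cat., THF, −30 °C), in which displacement of the allylic bromide is much faster than opening of the trisubstituted epoxide, should give 23 directly.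

3. Step 2. The allylic oxidation may stall at low conversion, run on to the enal, or attack internal allylic positions. The fallback builds the oxidised terminus by olefination instead of C–H oxidation; it sets out from 3 and comes back at 4. Terminal bromohydrin formation on 3 (NBS, THF/H2O, 0 °C) should give the bromohydrin (2E,6E)-10-bromo-11-hydroxy-3,7,11-trimethyldodeca-2,6-dien-1-yl acetate F4, and ring closure with DBU (CH2Cl2, rt), which spares the acetate, the epoxide (2E,6E)-10,11-epoxyfarnesyl acetate F5. Periodic acid cleavage (H5IO6, THF/Et2O, 0 °C) should give the aldehyde (4E,8E)-10-acetoxy-4,8-dimethyldeca-4,8-dienal F6. An E-selective Wittig reaction with the stabilised ylide Ph3P=C(CH3)CHO (toluene, 80 °C) should give the enal (2E,6E,10E)-3,7,11-trimethyl-12-oxododeca-2,6,10-trien-1-yl acetate F7, and Luche reduction (NaBH4, CeCl3·7H2O, MeOH, 0 °C) should give 4.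

**Further compounds**

F1 | step 16 | 2-[(2E)-3-methyloct-2-en-6-yn-1-yl]-1,4-dimethoxy-3-methylnaphthalene | CC#CCC/C(C)=C/Cc1c(C)c(OC)c2ccccc2c1OC
F2 | step 16 | 2-[(2E,6E)-7-iodo-3-methylocta-2,6-dien-1-yl]-1,4-dimethoxy-3-methylnaphthalene | I/C(C)=C/CC/C(C)=C/Cc1c(C)c(OC)c2ccccc2c1OC
F3 | step 13 | 6,7-epoxygeranyl bromide, 3-[(3E)-5-bromo-3-methylpent-3-en-1-yl]-2,2-dimethyloxirane, racemic | CC1(C)OC1CC/C(C)=C/CBr
F4 | step 2 | (2E,6E)-10-bromo-11-hydroxy-3,7,11-trimethyldodeca-2,6-dien-1-yl acetate, racemic | CC(C)(O)C(Br)CC/C(C)=C/CC/C(C)=C/COC(C)=O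
F5 | step 2 | (2E,6E)-10,11-epoxyfarnesyl acetate, racemic | CC1(C)OC1CC/C(C)=C/CC/C(C)=C/COC(C)=O
F6 | step 2 | (4E,8E)-10-acetoxy-4,8-dimethyldeca-4,8-dienal | O=CCC/C(C)=C/CC/C(C)=C/COC(C)=O
F7 | step 2 | (2E,6E,10E)-3,7,11-trimethyl-12-oxododeca-2,6,10-trien-1-yl acetate | O=C/C(C)=C/CC/C(C)=C/CC/C(C)=C/COC(C)=O
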